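**Two runs.** Start from what stays constant when the substrate charge moves.

in all of them: gas phase 27 mM (held)
- ochre: substrate 0.40 M; protic impurity 0.040 M; run made earlier
- amber: substrate 1.6 M; protic impurity 0.040 M; run made earlier
- flask: substrate 0.80 M; protic impurity 0.0400 M; time 8.0 min

| run | time / min | target / % |
|---|---|---|
| ochre | 0.417 | 63.3 |
| ochre | 0.833 | 76.9 |
| ochre | 2.00 | 80.8 |
| ochre | 5.00 | 80.5 |
| amber | 0.417 | 60.8 |
| amber | 0.833 | 76.2 |
| amber | 2.00 | 80.3 |
| amber | 5.00 | 80.9 |

(standard deviation of a reading: 0.5 percentage points)

- at the start none of the gas phase is in solution

* amount of target at 8.0 min, in percent of the substrate charged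
* concentration of dissolved gas in solution at 8.0 min, in percent of saturation

Ochre and amber differ in charge by a factor of 4.00. Yet their last readings at 5.00 min differ by 0.4 percentage points, with a scatter of 0.5 points on each. Take their mean as the plateau, 80.7% of the charge.

**Powers of ten.** Now go to logarithms. At its first reading, each run's target still lies below the plateau, and that gap, as a fraction of the plateau, gives a time per power of ten: 0.626 min for ochre and 0.686 min for amber. Their mean, 0.656 min, is the decade time: the time in which the unreacted fraction falls tenfold, constant for a pseudo-first-order decay. Both runs stand on the plateau at 5.00 min because that time is long against the decade time, 7.62 decades, while the change of charge moved the time per decade from 0.626 min to 0.686 min.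

**This flask.** Its charge lies between the two, so carry both numbers over. Since 8.0 min is 12.2 decades, reckon the target at 80.7%. Amber, with twice this charge, read 80.3% at 2.00 min, so expect dissolved gas near saturation in this flask once the substrate has reacted.

The forecast gives 80.7% (79.5% to 81.8%) and 98% of saturation (85% to 100%), holding that “Gas transfer therefore appears fast and not limiting”.

**The result.** The flask gives 81.0% and 99.8% of saturation.

    gas phase ⇌ dissolved gas, rate k1*(csat - [dissolved gas]) (kL = 23.0 s⁻¹)
    substrate + dissolved gas → target (k = 1.80 L mol⁻¹ s⁻¹)
    substrate → side product (k = 0.0110 s⁻¹)
    dissolved gas + protic impurity → quenched reagent (k = 0.190 L mol⁻¹ s⁻¹)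
    dissolved gas → decomposed reagent (k = 0.0460 s⁻¹)

At 0.625 min the half-life of substrate by the step into target is 0.24 min, short against 8.0 min, and the decade time puts the unreacted fraction at 6.03% by 0.800 min, where the flask holds 6.05%. Carried to the neighbouring flask with 0.016 M of protic impurity, the same decade time counts 12.2 decades by 8.00 min, and that neighbour holds 0% substrate and 81.0% target.

The data stem from a simulated flask on assumed constants, noise included.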